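The runs stem from a simulated flask for substances that don't exist; noise was put on by code.

I had no constants for this flask, so I drew one from the earlier readings.

| flask | starting material | partner | remark | time |
|---|---|---|---|---|
| ochre | 22 mM | 47 mM | run made earlier |  |
| green | 95 mM | 47 mM | run made earlier |  |
| birch | 15 mM | 47.0 mM |  | 10 h |
| elm | 20 mM | 47.0 mM |  | 10 h |
| ash | 30 mM | 47.0 mM |  | 10 h |
| larch | 50 mM | 47.0 mM |  | 10 h |
| cedar | 80 mM | 47.0 mM |  | 10 h |

| run | time / h | double product / % |
|---|---|---|
| ochre | 1.00 | 66.6 |
| ochre | 2.00 | 71.1 |
| ochre | 3.00 | 72.1 |
| ochre | 4.00 | 72.6 |
| ochre | 5.00 | 72.6 |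
| green | 0.417 | 5.8 |
| green | 0.833 | 3.9 |
| green | 1.33 | 1.4 |
| green | 2.50 | 0.4 |
| green | 5.00 | 0 |

(standard deviation of a reading: 0.5 percentage points)

- [double product] at the end for birch, elm, ash, larch, cedar, in this order
- how the row runs (falls all the way / falls, then rises / rises, then falls / hardly changes / rises all the way)

- "hardly changes" means that all values lie within two and a half points (for a concentration: within two and a half percent of the largest)
- a step back or a flat step of under half a percent of the largest counts as no turn

In the green run the double product fell from 5.8 % at 0.417 h to 1.4 % at 1.33 h, a reading still above the scatter. That is a loss of 1.56 /h, while the starting material beyond the partner's charge was 50.5 % of its own charge. Dividing that loss by this surplus gave my clearing constant, the first-order loss of double product per unit of surplus starting material: 32.4 /M/h. At a steady surplus the loss is pseudo-first-order, so the half-life is ln(2) over the constant times the surplus. The surplus was 6.00 % of the charge in larch, giving 7.12 h, and 41.2 % in cedar, giving 0.648 h. So I expected some double product to survive in larch, with 1.40 halvings in 10 h, and none to speak of in cedar, with 15.4.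

The forecast gave 14.8 mM, 18 mM, 8 mM, 0 mM and 0 mM, a row that rises, then falls, on the ground that the green run shows the double product “appearing and then vanishing” when starting material is in excess.

The flasks gave 12.2 mM, 15.1 mM, 15.6 mM, 2.21 mM and 0.00527 mM, a row that rises, then falls.

    starting material + partner → single product (k = 2.72 /M/min)
    partner + single product → double product (k = 2.93 /M/min)
    single product → decomposed reagent (k = 0.0159 /min)
    starting material + double product → side product (k = 0.372 /M/min)

Larch held 2.21 mM at the end, where the forecast had 0 mM. Its double product went from 8.73 % of the charge at 5.00 h to 4.42 % at 10.0 h, about half. With starting material at 10.4 % of the larch charge, the clearing constant gives a half-life of 4.10 h. In cedar, starting material stood at 41.3 % of the charge, which gives 0.648 h, and the double product fell from 0.264 % to 0.00659 % over the same interval, a halving every 0.939 h.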